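**Plan**
Cuts: first the C5'-C1'' bond between ring B and the side chain (Heck), then O1-C8a and C4-C4a of the pyranone ring C in one stroke, and last C2-C3 (formylation of an arylacetate).
Enabling feature: O1 and the C4 carbonyl sit on the neighbouring ring A carbons C8a and C4a, and the C5 oxygen stands next to C4a. This is the imprint of a 3-alkoxyaryne that takes a nucleophile at its far carbon and an electrophile at its near carbon.
Forward: ring A, bought as a phenol, becomes an ortho-silylaryl triflate in steps 1-3. Ring B, from 5-bromovanillin with its O-methyl group first moved from O3 to O4, becomes a formylated methyl arylacetate in steps 4-9.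
Ring C closes in step 10. The benzyl ethers are then exchanged for acetates, the five-carbon chain is joined at C5', and the acetates are taken off.
Stereochemistry: there is no stereocentre. The E alkene comes from syn insertion and syn beta-hydride elimination in the Heck coupling.

Key step: step 10

Assumption: the 3-oxopropanoate ester is drawn as its aldehyde tautomer although it should exist mainly as the hydrogen-bonded Z-enol, so its alpha carbon is not counted as a stereocentre.

**Route**

Step 1
Reactants: 1 3,5-bis(benzyloxy)phenol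
Product: 2 3,5-bis(benzyloxy)-2-bromophenol
Conditions: NBS (1.0 equiv), CH2Cl2, -78 °C to rt
Reagents that add atoms: N-bromosuccinimide, O=C1CCC(=O)N1Br
Why: Electrophilic aromatic bromination, in which the two equivalent positions ortho to the free hydroxyl are strongly activated and less crowded than C4 between the two benzyloxy groups, so one equivalent of NBS at low temperature should give mainly the 2-bromide.

Step 2
Reactants: 2 3,5-bis(benzyloxy)-2-bromophenol
Product: 3 [3,5-bis(benzyloxy)-2-bromophenoxy]trimethylsilane
Conditions: HMDS, THF, 70 °C; evaporate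
Reagents that add atoms: hexamethyldisilazane, C[Si](C)(C)N[Si](C)(C)C
Why: O-silylation of a phenol with HMDS needs no added base and leaves only a volatile by-product, so the moisture-sensitive silyl ether can be used after evaporation.

Step 3
Reactants: 3 [3,5-bis(benzyloxy)-2-bromophenoxy]trimethylsilane
Product: 6 3,5-bis(benzyloxy)-2-(trimethylsilyl)phenyl trifluoromethanesulfonate, via aryllithium 4 (not isolated), via lithium silylphenoxide 5 (not isolated)
Conditions: n-BuLi, THF, -78 °C; then Tf2O, -78 °C to 0 °C
Reagents that add atoms: trifluoromethanesulfonic anhydride, O=S(=O)(OS(=O)(=O)C(F)(F)F)C(F)(F)F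
Why: Bromine-lithium exchange outruns benzylic deprotonation at low temperature, the aryllithium undergoes a retro-Brook O-to-C silyl shift, and the resulting phenoxide is O-triflated in the same flask, which is the standard entry to ortho-silylaryl triflates.

Step 4
Reactants: 7 5-bromovanillin (3-bromo-4-hydroxy-5-methoxybenzaldehyde)
Product: 8 3-bromo-4,5-dihydroxybenzaldehyde
Conditions: BBr3, CH2Cl2, -78 °C to rt; then H2O
Reagents that add atoms: none
Why: Lewis acid cleavage of an aryl methyl ether, helped by boron binding to the neighbouring phenol, removes the methyl group of 7, which sits on the oxygen that must end as the free 3'-hydroxyl.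

Step 5
Reactants: 8 3-bromo-4,5-dihydroxybenzaldehyde
Product: 9 3-bromo-5-hydroxy-4-methoxybenzaldehyde
Conditions: MeI (1.1 equiv), Li2CO3, DMF, 50 °C
Reagents that add atoms: iodomethane, CI
Why: Chemoselective Williamson ether synthesis, in which the 4-hydroxyl (para to the aldehyde, ortho to bromine) is much the more acidic, so the weak base Li2CO3 should form only its phenoxide and one equivalent of MeI should methylate that oxygen alone.

Step 6
Reactants: 9 3-bromo-5-hydroxy-4-methoxybenzaldehyde
Product: 10 3-(benzyloxy)-5-bromo-4-methoxybenzaldehyde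
Conditions: BnBr, K2CO3, DMF, rt
Reagents that add atoms: benzyl bromide, BrCc1ccccc1
Why: Williamson ether synthesis on the only remaining phenol gives a protecting group that tolerates the hydride base, acidic methanol and fluoride to come.

Step 7
Reactants: 10 3-(benzyloxy)-5-bromo-4-methoxybenzaldehyde
Product: 11 1-(benzyloxy)-3-bromo-2-methoxy-5-[2-(methylsulfanyl)-2-(methylsulfinyl)ethenyl]benzene
Conditions: MeSCH2S(O)Me, Triton B (cat., 40% in MeOH), THF, reflux
Reagents that add atoms: methyl methylsulfinylmethyl sulfide, CSCS(C)=O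
Why: Knoevenagel-type condensation of the aldehyde with the acidic methylene group between the two sulfur atoms is well established for alkoxybenzaldehydes and brings in the missing carbon already at the carboxyl oxidation level.

Step 8
Reactants: 11 1-(benzyloxy)-3-bromo-2-methoxy-5-[2-(methylsulfanyl)-2-(methylsulfinyl)ethenyl]benzene
Product: 12 methyl 2-[3-(benzyloxy)-5-bromo-4-methoxyphenyl]acetate
Conditions: HCl/MeOH, 50 °C
Reagents that add atoms: methanol, CO
Why: Acid methanolysis of a ketene dithioacetal S-oxide (protonation at the benzylic carbon, addition of methanol, Pummerer-type loss of both sulfur groups) is the known second half of this one-carbon homologation and leaves the aryl benzyl ether and the bromide alone.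

Step 9
Reactants: 12 methyl 2-[3-(benzyloxy)-5-bromo-4-methoxyphenyl]acetate; 13 methyl formate
Product: 14 methyl 2-[3-(benzyloxy)-5-bromo-4-methoxyphenyl]-3-oxopropanoate
Conditions: NaH, THF, 0 °C to rt; then 1 M HCl
Reagents that add atoms: none
Why: Crossed Claisen condensation (C-formylation), in which methyl formate cannot enolise and the product is withdrawn as its stabilised sodium enolate, so the equilibrium is pulled to the formyl ester, and methyl esters on both partners rule out ester scrambling.

Step 10
Reactants: 14 methyl 2-[3-(benzyloxy)-5-bromo-4-methoxyphenyl]-3-oxopropanoate; 6 3,5-bis(benzyloxy)-2-(trimethylsilyl)phenyl trifluoromethanesulfonate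
Product: 18 5,7-bis(benzyloxy)-3-[3-(benzyloxy)-5-bromo-4-methoxyphenyl]-4H-chromen-4-one, via cesium Z-enolate 15 (not isolated), via 3,5-bis(benzyloxy)benzyne 16 (not isolated), via aryl anion 17 (not isolated)
Conditions: CsF (4 equiv), 6 (1.5 equiv, added slowly), THF, 65 °C
Reagents that add atoms: none
Why: Proposed new method: CsF turns 14 into the cesium-chelated Z-enolate 15 and, by attack on silicon with loss of triflate, turns 6 into aryne 16; the enolate oxygen adds to the aryne carbon remote from the flanking benzyloxy group (future C8a), and the aryl anion 17 so created at the future C4a adds to the ester carbonyl held cis to it and expels methoxide. The closest known reaction type is the annulation of arynes with salicylate esters to xanthones (O-arylation, then intramolecular acyl capture), in which the phenoxide is here replaced by the enolate of a formyl ester, a nucleophile class not yet shown in this role. Ring C closes in 6-exo-trig mode by addition-elimination at the ester carbon, so that O1-C8a and C4-C4a form in one operation, and no stereocentre arises. Regioselectivity on the aryne comes from the benzyloxy group next to the triple bond, whose inductive pull distorts the aryne and stabilises negative charge on the adjacent carbon, which should send the nucleophile to the far carbon and give the 5,7-dioxygenated pattern. Oxygen rather than carbon attack of the ambident enolate is favoured by the exposed terminal oxygen, by the loosely paired cesium ion and by the alpha-aryl group, which would force carbon attack to build a congested quaternary centre. THF is chosen because it cannot protonate 17, and the slow addition of an excess of 6 allows for aryne lost to the liberated methoxide.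

Step 11
Reactants: 18 5,7-bis(benzyloxy)-3-[3-(benzyloxy)-5-bromo-4-methoxyphenyl]-4H-chromen-4-one
Product: 19 3-(3-bromo-5-hydroxy-4-methoxyphenyl)-5,7-dihydroxy-4H-chromen-4-one
Conditions: BCl3, C6HMe5, CH2Cl2, -78 °C; then H2O
Reagents that add atoms: none
Why: Lewis acid debenzylation with a cation scavenger, in which BCl3 ionises aryl benzyl ethers at -78 °C and pentamethylbenzene traps the benzyl cation by Friedel-Crafts alkylation, should spare the aryl bromide (which hydrogenolysis would endanger), the methyl ether and the pyranone.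

Step 12
Reactants: 19 3-(3-bromo-5-hydroxy-4-methoxyphenyl)-5,7-dihydroxy-4H-chromen-4-one
Product: 20 3-[3-(acetyloxy)-5-bromo-4-methoxyphenyl]-4-oxo-4H-chromene-5,7-diyl diacetate
Conditions: Ac2O, pyridine, DMAP (cat.), CH2Cl2, rt
Reagents that add atoms: acetic anhydride, CC(=O)OC(C)=O
Why: DMAP-catalysed O-acylation also reaches the chelated 5-hydroxyl, and the acetates mask the acidic phenols during the palladium step and can later be removed without the acid that the tertiary allylic alcohol would not survive.

Step 13
Reactants: 20 3-[3-(acetyloxy)-5-bromo-4-methoxyphenyl]-4-oxo-4H-chromene-5,7-diyl diacetate; 21 2-methylbut-3-en-2-ol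
Product: 22 3-{3-(acetyloxy)-5-[(1E)-3-hydroxy-3-methylbut-1-en-1-yl]-4-methoxyphenyl}-4-oxo-4H-chromene-5,7-diyl diacetate
Conditions: Pd(OAc)2 (cat.), P(o-tol)3, Et3N, DMF, 90 °C
Reagents that add atoms: none
Why: Mizoroki-Heck reaction, in which zerovalent palladium inserts into the C-Br bond, the aryl group goes to the unsubstituted alkene terminus by syn insertion, and syn beta-hydride elimination can only take a benzylic hydrogen because the carbinol carbon bears none, so the conjugated E alkene should result without isomerisation to a ketone.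

Step 14
Reactants: 22 3-{3-(acetyloxy)-5-[(1E)-3-hydroxy-3-methylbut-1-en-1-yl]-4-methoxyphenyl}-4-oxo-4H-chromene-5,7-diyl diacetate
Product: 23 5,7-dihydroxy-3-{3-hydroxy-5-[(1E)-3-hydroxy-3-methylbut-1-en-1-yl]-4-methoxyphenyl}-4H-chromen-4-one
Conditions: K2CO3 (cat.), MeOH, 0 °C to rt; pH 7 buffer
Reagents that add atoms: none
Why: Base-catalysed transesterification (Zemplén-type methanolysis) of aryl acetates is fast at or below room temperature and, with a neutral work-up, should leave the pyranone ring, the E alkene and the acid-sensitive tertiary allylic alcohol unchanged.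

**Compound list**
1 | 3,5-bis(benzyloxy)phenol | Oc1cc(OCc2ccccc2)cc(OCc2ccccc2)c1 | starting material
2 | 3,5-bis(benzyloxy)-2-bromophenol | Oc1cc(OCc2ccccc2)cc(OCc2ccccc2)c1Br | intermediate
3 | [3,5-bis(benzyloxy)-2-bromophenoxy]trimethylsilane | C[Si](C)(C)Oc1cc(OCc2ccccc2)cc(OCc2ccccc2)c1Br | intermediate
4 | {2,4-bis(benzyloxy)-6-[(trimethylsilyl)oxy]phenyl}lithium (formed in the flask) | C[Si](C)(C)Oc1cc(OCc2ccccc2)cc(OCc2ccccc2)c1[Li] | intermediate
5 | lithium 3,5-bis(benzyloxy)-2-(trimethylsilyl)phenoxide (formed in the flask) | [Li+].[O-]c1cc(OCc2ccccc2)cc(OCc2ccccc2)c1[Si](C)(C)C | intermediate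
6 | 3,5-bis(benzyloxy)-2-(trimethylsilyl)phenyl trifluoromethanesulfonate | C[Si](C)(C)c1c(OCc2ccccc2)cc(OCc2ccccc2)cc1OS(=O)(=O)C(F)(F)F | intermediate
7 | 5-bromovanillin | COc1cc(C=O)cc(Br)c1O | starting material
8 | 3-bromo-4,5-dihydroxybenzaldehyde | Oc1cc(C=O)cc(Br)c1O | intermediate
9 | 3-bromo-5-hydroxy-4-methoxybenzaldehyde | COc1c(O)cc(C=O)cc1Br | intermediate
10 | 3-(benzyloxy)-5-bromo-4-methoxybenzaldehyde | COc1c(Br)cc(C=O)cc1OCc1ccccc1 | intermediate
11 | 1-(benzyloxy)-3-bromo-2-methoxy-5-[2-(methylsulfanyl)-2-(methylsulfinyl)ethenyl]benzene (alkene geometry not defined, racemic at sulfur; both elements vanish in step 8) | COc1c(Br)cc(C=C(SC)S(C)=O)cc1OCc1ccccc1 | intermediate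
12 | methyl 2-[3-(benzyloxy)-5-bromo-4-methoxyphenyl]acetate | COC(=O)Cc1cc(Br)c(OC)c(OCc2ccccc2)c1 | intermediate
13 | methyl formate | COC=O | starting material
14 | methyl 2-[3-(benzyloxy)-5-bromo-4-methoxyphenyl]-3-oxopropanoate (aldehyde tautomer drawn) | COC(=O)C(C=O)c1cc(Br)c(OC)c(OCc2ccccc2)c1 | intermediate
15 | cesium (Z)-2-[3-(benzyloxy)-5-bromo-4-methoxyphenyl]-3-methoxy-3-oxoprop-1-en-1-olate (formed in the flask) | [Cs+].[O-]/C=C(/c1cc(Br)c(OC)c(OCc2ccccc2)c1)C(=O)OC | intermediate
16 | 3,5-bis(benzyloxy)benzyne (1,2-didehydro-3,5-bis(benzyloxy)benzene, formed in the flask) | C1#CC(OCc2ccccc2)=CC(OCc2ccccc2)=C1 | intermediate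
17 | cesium salt of the 2-aryl anion of methyl (Z)-3-[3,5-bis(benzyloxy)phenoxy]-2-[3-(benzyloxy)-5-bromo-4-methoxyphenyl]prop-2-enoate (formed in the flask) | [Cs+].COC(=O)/C(=C\Oc1cc(OCc2ccccc2)cc(OCc2ccccc2)[c-]1)c1cc(Br)c(OC)c(OCc2ccccc2)c1 | intermediate
18 | 5,7-bis(benzyloxy)-3-[3-(benzyloxy)-5-bromo-4-methoxyphenyl]-4H-chromen-4-one | COc1c(Br)cc(-c2coc3cc(OCc4ccccc4)cc(OCc4ccccc4)c3c2=O)cc1OCc1ccccc1 | intermediate
19 | 3-(3-bromo-5-hydroxy-4-methoxyphenyl)-5,7-dihydroxy-4H-chromen-4-one | COc1c(O)cc(-c2coc3cc(O)cc(O)c3c2=O)cc1Br | intermediate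
20 | 3-[3-(acetyloxy)-5-bromo-4-methoxyphenyl]-4-oxo-4H-chromene-5,7-diyl diacetate | COc1c(Br)cc(-c2coc3cc(OC(C)=O)cc(OC(C)=O)c3c2=O)cc1OC(C)=O | intermediate
21 | 2-methylbut-3-en-2-ol | C=CC(C)(C)O | starting material
22 | 3-{3-(acetyloxy)-5-[(1E)-3-hydroxy-3-methylbut-1-en-1-yl]-4-methoxyphenyl}-4-oxo-4H-chromene-5,7-diyl diacetate | COc1c(OC(C)=O)cc(-c2coc3cc(OC(C)=O)cc(OC(C)=O)c3c2=O)cc1/C=C/C(C)(C)O | intermediate
23 | 5,7-dihydroxy-3-{3-hydroxy-5-[(1E)-3-hydroxy-3-methylbut-1-en-1-yl]-4-methoxyphenyl}-4H-chromen-4-one | COc1c(O)cc(-c2coc3cc(O)cc(O)c3c2=O)cc1/C=C/C(C)(C)O | target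

Total step count: 14.
Longest linear sequence: 11 steps (steps 4 to 14, from 7). Steps 1 to 3 form the shorter branch that joins at step 10.

**Steps most likely to fail**

1. Step 10. Three processes could divert it.
- The ambident enolate may attack the aryne through carbon, followed by transfer of the formyl group.
- The aryl anion may pick up a proton before it reaches the ester.
- O-arylation may occur from the E-enolate geometry, which cannot close.

The fallback builds ring C by the classical deoxybenzoin route. It sets out from 12 and comes back at 19. Saponification of 12 (LiOH, THF/H2O) would give 2-[3-(benzyloxy)-5-bromo-4-methoxyphenyl]acetic acid F1. Friedel-Crafts acylation of phloroglucinol with this acid in BF3·OEt2 at 80 °C would give the deoxybenzoin 2-[3-(benzyloxy)-5-bromo-4-methoxyphenyl]-1-(2,4,6-trihydroxyphenyl)ethan-1-one F2. One-carbon insertion and cyclodehydration with DMF, BF3·OEt2 and MsCl would give 3-[3-(benzyloxy)-5-bromo-4-methoxyphenyl]-5,7-dihydroxy-4H-chromen-4-one F3. The conditions of step 11 then remove its single benzyl ether and deliver 19.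

2. Step 13. Oxidative addition into the electron-rich C-Br bond beside the methoxy group may be slow. The temperature then needed may cause loss of acetates and dehydration of the tertiary allylic alcohol. The fallback replaces alkene insertion by a Suzuki-Miyaura cross-coupling, in which the E geometry is bought with the reagent and retained. It sets out from 20 and comes back at 22. Bromide 20 would be coupled with the purchasable (E)-2-methyl-4-(4,4,5,5-tetramethyl-1,3,2-dioxaborolan-2-yl)but-3-en-2-ol F4, using Pd(dppf)Cl2 (cat.) and CsF in dioxane at 80 °C.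

3. Step 1. Bromination para to the hydroxyl (at C4) and double bromination may compete with the wanted ortho attack. The fallback places silicon by directed ortho metalation instead of by a halogen. It sets out from 1 and comes back at 6, bypassing 2 to 5.
- Addition of 1 to isopropyl isocyanate (Et3N cat., CH2Cl2) would give 3,5-bis(benzyloxy)phenyl isopropylcarbamate F5.
- TBSOTf and TMEDA in Et2O would convert it in the flask into 3,5-bis(benzyloxy)phenyl N-(tert-butyldimethylsilyl)-N-isopropylcarbamate F6.
- n-BuLi at -78 °C should lithiate the position between the carbamate and a benzyloxy group, where both directing groups cooperate. TMSCl would then give 3,5-bis(benzyloxy)-2-(trimethylsilyl)phenyl N-(tert-butyldimethylsilyl)-N-isopropylcarbamate F7.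
- Work-up with aqueous NaHSO4 frees the nitrogen to give 3,5-bis(benzyloxy)-2-(trimethylsilyl)phenyl isopropylcarbamate F8.
- DBU and Et2NH in MeCN at 40 °C would release 3,5-bis(benzyloxy)-2-(trimethylsilyl)phenol F9, which PhNTf2 in the same flask converts into 6.

**Further compounds**
F1 | step 10 | 2-[3-(benzyloxy)-5-bromo-4-methoxyphenyl]acetic acid | OC(=O)Cc1cc(Br)c(OC)c(OCc2ccccc2)c1
F2 | step 10 | 2-[3-(benzyloxy)-5-bromo-4-methoxyphenyl]-1-(2,4,6-trihydroxyphenyl)ethan-1-one | COc1c(Br)cc(CC(=O)c2c(O)cc(O)cc2O)cc1OCc1ccccc1
F3 | step 10 | 3-[3-(benzyloxy)-5-bromo-4-methoxyphenyl]-5,7-dihydroxy-4H-chromen-4-one | COc1c(Br)cc(-c2coc3cc(O)cc(O)c3c2=O)cc1OCc1ccccc1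
F4 | step 13 | (E)-2-methyl-4-(4,4,5,5-tetramethyl-1,3,2-dioxaborolan-2-yl)but-3-en-2-ol | CC(C)(O)/C=C/B1OC(C)(C)C(C)(C)O1
F5 | step 1 | 3,5-bis(benzyloxy)phenyl isopropylcarbamate | CC(C)NC(=O)Oc1cc(OCc2ccccc2)cc(OCc2ccccc2)c1
F6 | step 1 | 3,5-bis(benzyloxy)phenyl N-(tert-butyldimethylsilyl)-N-isopropylcarbamate | CC(C)N(C(=O)Oc1cc(OCc2ccccc2)cc(OCc2ccccc2)c1)[Si](C)(C)C(C)(C)C
F7 | step 1 | 3,5-bis(benzyloxy)-2-(trimethylsilyl)phenyl N-(tert-butyldimethylsilyl)-N-isopropylcarbamate | CC(C)N(C(=O)Oc1cc(OCc2ccccc2)cc(OCc2ccccc2)c1[Si](C)(C)C)[Si](C)(C)C(C)(C)C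
F8 | step 1 | 3,5-bis(benzyloxy)-2-(trimethylsilyl)phenyl isopropylcarbamate | CC(C)NC(=O)Oc1cc(OCc2ccccc2)cc(OCc2ccccc2)c1[Si](C)(C)C
F9 | step 1 | 3,5-bis(benzyloxy)-2-(trimethylsilyl)phenol | Oc1cc(OCc2ccccc2)cc(OCc2ccccc2)c1[Si](C)(C)C
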